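**Retrosynthetic overview**
- The target comes from the fully assembled (3R)-8-formyl-5,7-dimethoxyisoflavan by chelation-controlled 7-O-demethylation and desilylation.
- The dihydropyran ring of the isoflavan (O1–C2) is closed last by a Mitsunobu reaction, after phenol-directed ortho-formylation (C8–CHO) of a phenol/primary alcohol obtained by hydride opening of a (3R)-3-aryl-dihydrocoumarin.
- Key bond C3–C(aryl): racemic 3-bromo-5,7-dimethoxychroman-2-one serves as an enolonium (lactone α-cation) equivalent and is joined to the ring B arylzinc by enantioconvergent CoI2/bis(oxazoline) coupling, which sets C3.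
- Fragments: 3,5-dimethoxyphenol + acrylic acid (lactone, then α-bromination); 4-bromoresorcinol + 3-chloro-3-methylbut-1-yne (propargyl Claisen to the 8-bromo-2,2-dimethylchromene).
- Ring order: temporary lactone ring on ring A, then the dimethylpyran on ring B, then lactone opening, then the isoflavan dihydropyran ring.

Assumption: the sense of induction of the cobalt–bis(oxazoline) catalyst on the bromo lactone is not known in advance; in step 6 whichever ligand enantiomer gives the (R) product is used.

**Step 1**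
Reactants: 1 3,5-dimethoxyphenol; 2 acrylic acid
Product: 4 5,7-dimethoxychroman-2-one, via aryl acrylate 3 (not isolated)
Conditions: Amberlyst-15 (sulfonic acid resin), toluene, reflux, Dean–Stark
Reagents that add atoms: none
Why: Acid-catalysed esterification gives the aryl acrylate, whose tether delivers the acrylate β-carbon to the very electron-rich ortho carbon (intramolecular Friedel–Crafts conjugate alkylation), and the symmetry of 1 makes both ortho positions identical.

**Step 2**
Reactants: 4 5,7-dimethoxychroman-2-one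
Product: 6 rac-3-bromo-5,7-dimethoxychroman-2-one, via silyl ketene acetal 5 (not isolated)
Conditions: LiN(SiMe3)2, Me3SiCl, THF, −78 °C; then NBS, THF, −78 °C
Reagents that add atoms: N-bromosuccinimide, O=C1CCC(=O)N1Br
Why: Kinetic enolisation with in situ silylation gives a silyl ketene acetal that is far more nucleophilic than the dimethoxyarene and is brominated at C3 by NBS (electrophilic α-halogenation); the racemate is acceptable because the next coupling is stereoconvergent.

**Step 3**
Reactants: 7 4-bromoresorcinol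
Product: 8 2-bromo-5-(triisopropylsilyloxy)phenol
Conditions: i-Pr3SiCl (1.05 equiv), imidazole, CH2Cl2, 0 °C
Reagents that add atoms: triisopropylsilyl chloride, CC(C)[Si](Cl)(C(C)C)C(C)C
Why: Sterically controlled silyl ether formation: the bulky silyl chloride reacts at the unhindered hydroxyl para to bromine and not at the hydroxyl flanked by bromine.

**Step 4**
Reactants: 8 2-bromo-5-(triisopropylsilyloxy)phenol; 9 3-chloro-3-methylbut-1-yne
Product: 10 1-bromo-2-(2-methylbut-3-yn-2-yloxy)-4-(triisopropylsilyloxy)benzene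
Conditions: DBU, CuCl2·2H2O (1 mol %), MeCN, 0 °C
Reagents that add atoms: none
Why: Copper-catalysed propargylic O-alkylation (Godfrey conditions) etherifies even hindered phenols with tertiary propargyl chlorides under mild base that leaves the silyl ether intact.

**Step 5**
Reactants: 10 1-bromo-2-(2-methylbut-3-yn-2-yloxy)-4-(triisopropylsilyloxy)benzene
Product: 12 8-bromo-2,2-dimethyl-5-(triisopropylsilyloxy)-2H-chromene, via allenyl phenol 11 (not isolated)
Conditions: PhNEt2, 185 °C
Reagents that add atoms: none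
Why: The aromatic propargyl Claisen rearrangement can only end at the free ortho carbon between the two oxygens, and the allenyl phenol then closes the 2,2-dimethylpyran by 1,5-hydrogen shift and oxa-6π electrocyclisation, fixing bromine ortho to the pyran oxygen and para to the silyloxy group.

**Step 6 (key step)**
Reactants: 12 8-bromo-2,2-dimethyl-5-(triisopropylsilyloxy)-2H-chromene; 6 rac-3-bromo-5,7-dimethoxychroman-2-one
Product: 15 (3R)-3-[2,2-dimethyl-5-(triisopropylsilyloxy)-2H-chromen-8-yl]-5,7-dimethoxychroman-2-one, via arylmagnesium bromide 13 (not isolated), via arylzinc bromide 14 (not isolated)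
Conditions: 12, Mg, LiCl, THF, 25 °C; ZnBr2, 0 °C; then 6, CoI2 (10 mol %), Ph-BOX [2,2'-(propane-2,2-diyl)bis(4-phenyl-4,5-dihydrooxazole)] (12 mol %, the enantiomer that gives 15), THF, −25 °C
Reagents that add atoms: none
Why: Proposed new method: the C3–Br bond of the racemic bromo lactone (an enolonium equivalent) is reduced by low-valent cobalt to a planar lactone α-radical that has lost its configuration, this radical is captured by the chiral bis(oxazoline)–arylcobalt species and reductive elimination from trivalent cobalt fixes C3 as (R) from both enantiomers of 6, while the non-basic arylzinc should avoid lactone opening, HBr loss to the coumarin and epimerisation of the product; the closest known reaction type is the CoI2/bis(oxazoline)- and NiCl2·glyme/diamine-catalysed stereoconvergent Kumada, Negishi and Hiyama arylation of racemic acyclic α-bromo esters, which has not been run on a dihydrocoumarin.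

**Step 7**
Reactants: 15 (3R)-3-[2,2-dimethyl-5-(triisopropylsilyloxy)-2H-chromen-8-yl]-5,7-dimethoxychroman-2-one
Product: 16 2-{(2R)-2-[2,2-dimethyl-5-(triisopropylsilyloxy)-2H-chromen-8-yl]-3-hydroxypropyl}-3,5-dimethoxyphenol
Conditions: LiAlH4, THF, −20 → 0 °C
Reagents that add atoms: none
Why: Hydride reduction of the aryl lactone is fast at low temperature and gives the phenol and the primary alcohol directly, so C3 is taken out of the enolisable α-position before it can epimerise.

**Step 8**
Reactants: 16 2-{(2R)-2-[2,2-dimethyl-5-(triisopropylsilyloxy)-2H-chromen-8-yl]-3-hydroxypropyl}-3,5-dimethoxyphenol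
Product: 18 3-{(2R)-2-[2,2-dimethyl-5-(triisopropylsilyloxy)-2H-chromen-8-yl]-3-hydroxypropyl}-2-hydroxy-4,6-dimethoxybenzaldehyde, via salicyl alcohol 17 (not isolated)
Conditions: MgCl2, Et3N, (CH2O)n, MeCN, 75 °C; dilute aq. HCl work-up
Reagents that add atoms: paraformaldehyde (as formaldehyde), C=O
Why: Casnati–Skattebøl ortho-formylation: the magnesium phenoxide delivers formaldehyde only to the one free ortho carbon (the future C8) and a second formaldehyde oxidises the benzylic alkoxide by hydride transfer, so the position between the two methoxy groups and the silylated ring B are not touched.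

**Step 9**
Reactants: 18 3-{(2R)-2-[2,2-dimethyl-5-(triisopropylsilyloxy)-2H-chromen-8-yl]-3-hydroxypropyl}-2-hydroxy-4,6-dimethoxybenzaldehyde
Product: 19 (3R)-3-[2,2-dimethyl-5-(triisopropylsilyloxy)-2H-chromen-8-yl]-5,7-dimethoxychroman-8-carbaldehyde
Conditions: PPh3, DIAD, THF (0.02 M), 0 °C → rt
Reagents that add atoms: none
Why: Intramolecular Mitsunobu etherification: the acidic salicylaldehyde phenol displaces the activated primary alcohol to close the six-membered ring, and the stereocentre one carbon away is not involved.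

**Step 10**
Reactants: 19 (3R)-3-[2,2-dimethyl-5-(triisopropylsilyloxy)-2H-chromen-8-yl]-5,7-dimethoxychroman-8-carbaldehyde
Product: 21 (3R)-7-hydroxy-3-(5-hydroxy-2,2-dimethyl-2H-chromen-8-yl)-5-methoxychroman-8-carbaldehyde (target), via silyl ether 20 (not isolated)
Conditions: BCl3, CH2Cl2, −78 → −20 °C; H2O quench at −78 °C, evaporate; then Bu4NF, AcOH, THF, 0 °C
Reagents that add atoms: none
Why: BCl3 chelated between the aldehyde and the ortho methoxy oxygen cleaves only that methyl ether (chelation-controlled demethylation; the para 5-methoxy group and the β-branched ring ether react far more slowly), and buffered fluoride then removes the silyl ether without touching the chromene.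

**Compound list**
1 | 3,5-dimethoxyphenol | COc1cc(O)cc(OC)c1 | starting material
2 | acrylic acid | C=CC(=O)O | starting material
3 | 3,5-dimethoxyphenyl prop-2-enoate (aryl acrylate) | C=CC(=O)Oc1cc(OC)cc(OC)c1 | intermediate
4 | 5,7-dimethoxychroman-2-one | COc1cc(OC)cc2c1CCC(=O)O2 | intermediate
5 | 5,7-dimethoxy-2-(trimethylsilyloxy)-4H-chromene (silyl ketene acetal) | COc1cc(OC)cc2c1CC=C(O[Si](C)(C)C)O2 | intermediate
6 | rac-3-bromo-5,7-dimethoxychroman-2-one | COc1cc(OC)cc2c1CC(Br)C(=O)O2 | intermediate
7 | 4-bromoresorcinol | Oc1ccc(Br)c(O)c1 | starting material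
8 | 2-bromo-5-(triisopropylsilyloxy)phenol | CC(C)[Si](Oc1ccc(Br)c(O)c1)(C(C)C)C(C)C | intermediate
9 | 3-chloro-3-methylbut-1-yne | C#CC(C)(C)Cl | starting material
10 | 1-bromo-2-(2-methylbut-3-yn-2-yloxy)-4-(triisopropylsilyloxy)benzene | CC(C)[Si](Oc1ccc(Br)c(OC(C)(C)C#C)c1)(C(C)C)C(C)C | intermediate
11 | 6-bromo-2-(3-methylbuta-1,2-dien-1-yl)-3-(triisopropylsilyloxy)phenol (allenyl phenol) | CC(C)=C=Cc1c(O)c(Br)ccc1O[Si](C(C)C)(C(C)C)C(C)C | intermediate
12 | 8-bromo-2,2-dimethyl-5-(triisopropylsilyloxy)-2H-chromene | CC(C)[Si](Oc1ccc(Br)c2OC(C)(C)C=Cc12)(C(C)C)C(C)C | intermediate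
13 | [2,2-dimethyl-5-(triisopropylsilyloxy)-2H-chromen-8-yl]magnesium bromide | Br[Mg]c1ccc(O[Si](C(C)C)(C(C)C)C(C)C)c2C=CC(C)(C)Oc12 | intermediate
14 | [2,2-dimethyl-5-(triisopropylsilyloxy)-2H-chromen-8-yl]zinc bromide | Br[Zn]c1ccc(O[Si](C(C)C)(C(C)C)C(C)C)c2C=CC(C)(C)Oc12 | intermediate
15 | (3R)-3-[2,2-dimethyl-5-(triisopropylsilyloxy)-2H-chromen-8-yl]-5,7-dimethoxychroman-2-one | COc1cc(OC)cc2c1C[C@H](c1ccc(O[Si](C(C)C)(C(C)C)C(C)C)c3C=CC(C)(C)Oc13)C(=O)O2 | intermediate
16 | 2-{(2R)-2-[2,2-dimethyl-5-(triisopropylsilyloxy)-2H-chromen-8-yl]-3-hydroxypropyl}-3,5-dimethoxyphenol | COc1cc(OC)cc(O)c1C[C@H](c1ccc(O[Si](C(C)C)(C(C)C)C(C)C)c2C=CC(C)(C)Oc12)CO | intermediate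
17 | 6-{(2R)-2-[2,2-dimethyl-5-(triisopropylsilyloxy)-2H-chromen-8-yl]-3-hydroxypropyl}-2-(hydroxymethyl)-3,5-dimethoxyphenol (salicyl alcohol) | COc1cc(OC)c(CO)c(O)c1C[C@H](c1ccc(O[Si](C(C)C)(C(C)C)C(C)C)c2C=CC(C)(C)Oc12)CO | intermediate
18 | 3-{(2R)-2-[2,2-dimethyl-5-(triisopropylsilyloxy)-2H-chromen-8-yl]-3-hydroxypropyl}-2-hydroxy-4,6-dimethoxybenzaldehyde | COc1cc(OC)c(C=O)c(O)c1C[C@H](c1ccc(O[Si](C(C)C)(C(C)C)C(C)C)c2C=CC(C)(C)Oc12)CO | intermediate
19 | (3R)-3-[2,2-dimethyl-5-(triisopropylsilyloxy)-2H-chromen-8-yl]-5,7-dimethoxychroman-8-carbaldehyde | COc1cc(OC)c(C=O)c2c1C[C@H](c1ccc(O[Si](C(C)C)(C(C)C)C(C)C)c3C=CC(C)(C)Oc13)CO2 | intermediate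
20 | (3R)-3-[2,2-dimethyl-5-(triisopropylsilyloxy)-2H-chromen-8-yl]-7-hydroxy-5-methoxychroman-8-carbaldehyde (silyl ether) | COc1cc(O)c(C=O)c2c1C[C@H](c1ccc(O[Si](C(C)C)(C(C)C)C(C)C)c3C=CC(C)(C)Oc13)CO2 | intermediate
21 | (3R)-7-hydroxy-3-(5-hydroxy-2,2-dimethyl-2H-chromen-8-yl)-5-methoxychroman-8-carbaldehyde | COc1cc(O)c(C=O)c2c1C[C@H](c1ccc(O)c3c1OC(C)(C)C=C3)CO2 | target

**Step count**
Total: 10 steps. Longest linear sequence: 8 steps (7 → 21 through steps 3–10); the ring A branch (steps 1–2) joins at step 6.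

**Steps most likely to fail, with fallbacks**

Step 6 is the riskiest. The lactone is outside the documented substrate class, HBr loss to 5,7-dimethoxycoumarin can compete, and the enantioselectivity on a cyclic aryl ester is unknown. The fallback sets out from 4 and returns at 16, using an acyclic α-bromo ester of the class for which the cobalt coupling is documented.
- Lactone 4 is opened with PhCH2OH/NaH (THF, 0 °C) and the phenoxide is capped in the same flask with MeOCH2Cl to give benzyl 3-[2,4-dimethoxy-6-(methoxymethoxy)phenyl]propanoate F1.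
- α-Bromination (LiN(SiMe3)2, THF, −78 °C; then NBS) gives benzyl 2-bromo-3-[2,4-dimethoxy-6-(methoxymethoxy)phenyl]propanoate F2.
- Coupling of F2 with 14 under the step 6 conditions, with Ph-BOX of the required handedness, gives benzyl (2R)-2-[2,2-dimethyl-5-(triisopropylsilyloxy)-2H-chromen-8-yl]-3-[2,4-dimethoxy-6-(methoxymethoxy)phenyl]propanoate F3.
- LiAlH4 (THF, 0 °C) reduces F3 to (2R)-2-[2,2-dimethyl-5-(triisopropylsilyloxy)-2H-chromen-8-yl]-3-[2,4-dimethoxy-6-(methoxymethoxy)phenyl]propan-1-ol F4.
- Catalytic HCl in MeOH (rt) removes the methoxymethyl ether, leaves the aryl silyl ether, and returns 16.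

Step 2 is next. The aryl lactone enolate can open, NBS can brominate the dimethoxyarene, and the bromo lactone can lose HBr on work-up. The fallback sets out from 1 and returns at 6, with the bromine in place before the ring is formed. Esterification of 1 with 2-bromoacrylic acid (DCC, cat. DMAP, CH2Cl2, 0 °C) gives 3,5-dimethoxyphenyl 2-bromoprop-2-enoate F5. CF3SO3H (CH2Cl2, 0 °C) then closes the lactone by intramolecular Friedel–Crafts conjugate alkylation to 6, with no base and no electrophilic bromine.

Step 8 is third. The very electron-rich phenol can condense with its own salicyl alcohol to diarylmethanes, and the free primary alcohol consumes reagent. The fallback sets out from 16 and returns at 19 by reversing the order of ring closure and formylation. Mitsunobu closure first (PPh3, DIAD, THF, 0 °C → rt) gives (3R)-3-[2,2-dimethyl-5-(triisopropylsilyloxy)-2H-chromen-8-yl]-5,7-dimethoxychroman F6. Vilsmeier–Haack formylation (POCl3, DMF, 0 °C → rt; aq. NaOAc) then gives 19. It should enter C8, the site where 5,7-dialkoxyflavans take electrophiles, because C6 is shielded by two methoxy groups.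

**Further compounds**
F1 | step 6 | benzyl 3-[2,4-dimethoxy-6-(methoxymethoxy)phenyl]propanoate | COCOc1cc(OC)cc(OC)c1CCC(=O)OCc1ccccc1
F2 | step 6 | benzyl 2-bromo-3-[2,4-dimethoxy-6-(methoxymethoxy)phenyl]propanoate (racemic) | COCOc1cc(OC)cc(OC)c1CC(Br)C(=O)OCc1ccccc1
F3 | step 6 | benzyl (2R)-2-[2,2-dimethyl-5-(triisopropylsilyloxy)-2H-chromen-8-yl]-3-[2,4-dimethoxy-6-(methoxymethoxy)phenyl]propanoate | COCOc1cc(OC)cc(OC)c1C[C@H](c1ccc(O[Si](C(C)C)(C(C)C)C(C)C)c2C=CC(C)(C)Oc12)C(=O)OCc1ccccc1
F4 | step 6 | (2R)-2-[2,2-dimethyl-5-(triisopropylsilyloxy)-2H-chromen-8-yl]-3-[2,4-dimethoxy-6-(methoxymethoxy)phenyl]propan-1-ol | COCOc1cc(OC)cc(OC)c1C[C@H](c1ccc(O[Si](C(C)C)(C(C)C)C(C)C)c2C=CC(C)(C)Oc12)CO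
F5 | step 2 | 3,5-dimethoxyphenyl 2-bromoprop-2-enoate | C=C(Br)C(=O)Oc1cc(OC)cc(OC)c1
F6 | step 8 | (3R)-3-[2,2-dimethyl-5-(triisopropylsilyloxy)-2H-chromen-8-yl]-5,7-dimethoxychroman | COc1cc(OC)cc2c1C[C@H](c1ccc(O[Si](C(C)C)(C(C)C)C(C)C)c3C=CC(C)(C)Oc13)CO2
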